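**Strategy.** The carboxyl carbon of the side chain lies two atoms from C6 of flavone ring A and can reach O5 through a six-membered ring, so the target is treated as the hydrolysed form of a 4-phenyl-dihydropyranone fused across O5–C5–C6. That lactone is disconnected at CH2–C(=O) and C(=O)–O5 into carbon monoxide and a 5-hydroxy-6-(1-phenylvinyl)flavone. A single enantioselective palladium hydride cyclocarbonylation should add H to the diaryl carbon, insert CO at the CH2 terminus and let the 5-hydroxyl capture the acyl, closing the ring and setting the only stereocentre (R). The precursor is 7,4′-di-O-benzylapigenin bearing the 1,1-diarylethene at C6, made by benzylation, C6 iodination and Suzuki coupling.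

Key step: step 4

Remark (assumption): the target stereocentre is (R) by CIP (flavone C6 > phenyl > CH2CO2H > H), and lactone 8 carries the same descriptor and spatial arrangement. Which antipode of the bisphosphine delivers (R) cannot be predicted with confidence. It is assumed that a short ligand screen fixes it before scale-up; (R)-DTBM-SEGPHOS is written below and its antipode is used if the sense proves opposite.

**Step 1**
Reactants: 1 apigenin; 2 benzyl bromide
Product: 3 7-(benzyloxy)-2-[4-(benzyloxy)phenyl]-5-hydroxy-4H-chromen-4-one (7,4′-di-O-benzylapigenin)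
Conditions: BnBr (2.2 equiv), K2CO3 (2.5 equiv), DMF, rt to 50 °C
Reagents that add atoms: benzyl bromide (the second equivalent, which supplies the second benzyl group), BrCc1ccccc1
Why: Twofold Williamson ether synthesis, in which the 7- and 4′-phenoxides are each alkylated by one equivalent of benzyl bromide while the 5-OH, hydrogen-bonded to the C4 carbonyl, is much less acidic and nucleophilic and should stay free under carbonate.

**Step 2**
Reactants: 3 7,4′-di-O-benzylapigenin
Product: 4 7-(benzyloxy)-2-[4-(benzyloxy)phenyl]-5-hydroxy-6-iodo-4H-chromen-4-one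
Conditions: BnNMe3·ICl2 (1.1 equiv), CaCO3 (3 equiv), CH2Cl2/MeOH (5:2), rt
Reagents that add atoms: benzyltrimethylammonium dichloroiodate, C[N+](C)(C)Cc1ccccc1.Cl[I-]Cl
Why: Electrophilic aromatic iodination, for which dichloroiodate is known to attack 5-hydroxy-7-alkoxyflavones at C6 (ortho to the chelated hydroxyl) rather than C8, ring B and the benzyl rings being far less activated and CaCO3 scavenging the HCl.

**Step 3**
Reactants: 4 6-iodo-7,4′-di-O-benzylapigenin; 5 1-phenylvinylboronic acid pinacol ester
Product: 6 7-(benzyloxy)-2-[4-(benzyloxy)phenyl]-5-hydroxy-6-(1-phenylvinyl)-4H-chromen-4-one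
Conditions: 5 (1.5 equiv), Pd(OAc)2 (5 mol%), SPhos (10 mol%), K3PO4 (3 equiv), toluene/H2O (10:1), 90 °C
Reagents that add atoms: none
Why: Suzuki–Miyaura coupling, in which the aryl iodide adds oxidatively with ease and the bulky electron-rich biarylphosphine supports transmetalation and reductive elimination at the doubly ortho-substituted carbon, the chelated 5-OH being tolerated as its phenoxide.

**Step 4**
Reactants: 6 5-hydroxy-6-(1-phenylvinyl)-7,4′-di-O-benzylflavone; 7 carbon monoxide
Product: 8 (4R)-5-(benzyloxy)-8-[4-(benzyloxy)phenyl]-4-phenyl-3,4-dihydro-2H,10H-pyrano[2,3-f]chromene-2,10-dione (4-phenyl-dihydropyranone fused at O5–C5–C6 of 7,4′-di-O-benzylapigenin)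
Conditions: Pd(OAc)2 (5 mol%), (R)-DTBM-SEGPHOS (6 mol%), TsOH·H2O (10 mol%), CO (20 bar), toluene, 80 °C
Reagents that add atoms: none
Why: Proposed new method: Pd(OAc)2, the bisphosphine and two equivalents of TsOH per palladium should generate a cationic L2Pd–H under CO, which adds across the 1,1-diarylethene with hydride going to the diaryl carbon and palladium to the CH2 terminus; CO then inserts into the primary Pd–C bond and the acylpalladium is captured by the neighbouring 5-OH, releasing 8 and regenerating Pd–H. The closest known reaction types are the palladium-catalysed cyclocarbonylation of 2-alkenylphenols to benzo-fused lactones and the enantioselective palladium hydride hydroesterification of vinylarenes and 1,1-disubstituted alkenes with CO and alcohols or phenols, neither of which has been shown on a flavone with an intramolecularly hydrogen-bonded phenol as the acyl acceptor. The one new ring (O5, C5, C6, CHPh, CH2, C=O) closes in a 6-exo-trig mode by attack of O5 on the acyl carbon. The stereocentre arises when hydride is transferred to one enantiotopic face of the alkene and is under ligand control, helped by the difference between the two aryl groups: the flavone ring, flanked by O5 and O7, is forced out of the alkene plane while the phenyl stays conjugated; because hydride insertion is reversible, the ligand in effect selects which diastereomeric alkyl- or acylpalladium proceeds to product. The step needs linear regioselectivity and capture by O5 alone: the first is secured by the fully substituted alkene carbon, since a branched product would require CO insertion at a tertiary dibenzylic palladium that instead reverts by beta-hydride elimination, and the second by the benzyl ethers, which leave O5 as the only nucleophile.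

**Step 5**
Reactants: 8 benzylated lactone
Product: 10 (3R)-3-[5,7-dihydroxy-2-(4-hydroxyphenyl)-4-oxo-4H-chromen-6-yl]-3-phenylpropanoic acid (target), via debenzylated lactone 9 (not isolated)
Conditions: H2 (1 atm), Pd/C (10 wt% palladium on carbon), THF, rt; filter through Celite under Ar; then LiOH (5 equiv), THF/H2O, 0 °C to rt under Ar; 1 M HCl to pH 3–4, 0 °C; EtOAc extraction
Reagents that add atoms: lithium hydroxide, [Li+].[OH-]
Why: Catalytic hydrogenolysis should cleave both benzyl aryl ethers under neutral conditions, and saponification of the aryl lactone (phenoxide leaving group) should proceed at 0 °C; the stereocentre is beta to the carbonyl, carries no acidic hydrogen and should remain (R), while cold acidification and prompt extraction limit re-lactonisation.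

**Compound list**
1 | apigenin | O=c1cc(-c2ccc(O)cc2)oc2cc(O)cc(O)c12 | starting material
2 | benzyl bromide | BrCc1ccccc1 | starting material
3 | 7-(benzyloxy)-2-[4-(benzyloxy)phenyl]-5-hydroxy-4H-chromen-4-one | O=c1cc(-c2ccc(OCc3ccccc3)cc2)oc2cc(OCc3ccccc3)cc(O)c12 | intermediate
4 | 7-(benzyloxy)-2-[4-(benzyloxy)phenyl]-5-hydroxy-6-iodo-4H-chromen-4-one | O=c1cc(-c2ccc(OCc3ccccc3)cc2)oc2cc(OCc3ccccc3)c(I)c(O)c12 | intermediate
5 | 1-phenylvinylboronic acid pinacol ester | C=C(B1OC(C)(C)C(C)(C)O1)c1ccccc1 | starting material
6 | 7-(benzyloxy)-2-[4-(benzyloxy)phenyl]-5-hydroxy-6-(1-phenylvinyl)-4H-chromen-4-one | C=C(c1ccccc1)c1c(OCc2ccccc2)cc2oc(-c3ccc(OCc4ccccc4)cc3)cc(=O)c2c1O | intermediate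
7 | carbon monoxide | [C-]#[O+] | starting material
8 | (4R)-5-(benzyloxy)-8-[4-(benzyloxy)phenyl]-4-phenyl-3,4-dihydro-2H,10H-pyrano[2,3-f]chromene-2,10-dione | O=C1C[C@H](c2ccccc2)c2c(OCc3ccccc3)cc3oc(-c4ccc(OCc5ccccc5)cc4)cc(=O)c3c2O1 | intermediate
9 | (4R)-5-hydroxy-8-(4-hydroxyphenyl)-4-phenyl-3,4-dihydro-2H,10H-pyrano[2,3-f]chromene-2,10-dione | O=C1C[C@H](c2ccccc2)c2c(O)cc3oc(-c4ccc(O)cc4)cc(=O)c3c2O1 | intermediate
10 | (3R)-3-[5,7-dihydroxy-2-(4-hydroxyphenyl)-4-oxo-4H-chromen-6-yl]-3-phenylpropanoic acid | O=C(O)C[C@H](c1ccccc1)c1c(O)cc2oc(-c3ccc(O)cc3)cc(=O)c2c1O | target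

**Total step count:** 5. **Longest linear sequence:** 5 steps (apigenin to target).

**Steps most likely to fail**

1. Step 4 (proposed new method). The hydrogen-bonded 5-OH may intercept the acylpalladium too slowly for turnover, the palladium hydride may merely reduce or oligomerise the acid-sensitive diarylethene, or facial discrimination in the hydride transfer may be poor. The fallback uses known chemistry, sets out from iodide 4 and returns at lactone 8. Mizoroki–Heck coupling of 4 with methyl acrylate (Pd(OAc)2, P(o-tol)3, Et3N, DMF, 100 °C) should give methyl (E)-3-[7-(benzyloxy)-2-[4-(benzyloxy)phenyl]-5-hydroxy-4-oxo-4H-chromen-6-yl]prop-2-enoate F1. Phosphine-catalysed isomerisation–lactonisation of this E-2-hydroxycinnamate (Bu3P 20 mol%, MeOH/THF, 70 °C) should give the fused coumarin 5-(benzyloxy)-8-[4-(benzyloxy)phenyl]-2H,10H-pyrano[2,3-f]chromene-2,10-dione F2. A Hayashi–Miyaura asymmetric 1,4-addition of phenylboronic acid (Rh(acac)(C2H4)2, (R)-SEGPHOS, dioxane/H2O, 60 °C), a reaction established for coumarins giving 4-arylchroman-2-ones, should then deliver 8. The ligand hand is expected by analogy with simple coumarins and would be confirmed. The fully substituted C2 of the flavone enone should not compete as an acceptor.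

2. Step 3. Transmetalation at the doubly ortho-substituted arylpalladium may be slow, allowing protodeboronation of the alpha-substituted vinylboronate and hydrodeiodination of 4. The fallback sets out from 4 and returns at 6: Barluenga coupling with commercial acetophenone N-tosylhydrazone (Pd2(dba)3, XPhos, LiOtBu, 1,4-dioxane, 100 °C). A palladium carbene formed from the diazo compound generated in the flask undergoes aryl migration and beta-hydride elimination to give the 1,1-diarylethene without any organoboron partner. No compound outside the list is made (F0).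

3. Step 5. The hydroxy acid may re-close to a lactone (onto O5 or the freed O7) during acidification and concentration, and prolonged hydrogenation may begin to saturate the pyranone C2=C3 bond. The fallback sets out from 8 and returns at target 10. Base-catalysed alcoholysis of the aryl lactone with benzyl alcohol (BnOH 5 equiv, catalytic K2CO3, THF, rt, neutralised before concentration) should give benzyl (3R)-3-[7-(benzyloxy)-2-[4-(benzyloxy)phenyl]-5-hydroxy-4-oxo-4H-chromen-6-yl]-3-phenylpropanoate F3, in which the chelated 5-OH is a poor nucleophile for re-closure. One neutral hydrogenolysis (H2, Pd/C, EtOAc/THF, rt, monitored closely) then removes all three benzyl groups and should release 10 with no aqueous base or acid in the last operation.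

**Further compounds**
F1 | step 4 | methyl (E)-3-[7-(benzyloxy)-2-[4-(benzyloxy)phenyl]-5-hydroxy-4-oxo-4H-chromen-6-yl]prop-2-enoate | COC(=O)/C=C/c1c(OCc2ccccc2)cc2oc(-c3ccc(OCc4ccccc4)cc3)cc(=O)c2c1O
F2 | step 4 | 5-(benzyloxy)-8-[4-(benzyloxy)phenyl]-2H,10H-pyrano[2,3-f]chromene-2,10-dione | O=C1C=Cc2c(OCc3ccccc3)cc3oc(-c4ccc(OCc5ccccc5)cc4)cc(=O)c3c2O1
F0 | step 3 | none | none
F3 | step 5 | benzyl (3R)-3-[7-(benzyloxy)-2-[4-(benzyloxy)phenyl]-5-hydroxy-4-oxo-4H-chromen-6-yl]-3-phenylpropanoate | O=C(OCc1ccccc1)C[C@H](c1ccccc1)c1c(OCc2ccccc2)cc2oc(-c3ccc(OCc4ccccc4)cc3)cc(=O)c2c1O
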